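**Strategy.** The route rests on breaking C7–C8 of the ten-membered carbocycle. The lactone carbons C12–C11(=C13)–C7–C6 are read as a transposed 3-(stannylmethyl)butenolide whose γ-carbon C7 is nucleophilic toward a C8 aldehyde. One Lewis-acid-promoted SE2′ allylation therefore forges C7–C8, closes the ten-membered ring, sets C7 and C8 under control of C6, and unveils the exocyclic C11=C13 methylene of the γ-lactone. The cyclisation substrate is an open-chain aldehyde carrying the C10 triethylsilyl ether, an E-C1=C2 alkene, the C3 carbinol as its TBS ether, the Z-C4=C5 alkene and the (6R)-butenolide with a CH2SnBu3 group on C11.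

Key step: step 19

Remark (assumption): germacranolide numbering is used throughout (epoxide C1–C2, ketone C3, C4(Me)=C5, lactone O on C6, ester O on C8, carbinol C10, lactone C=O C12, methylene C13); the C3 carbinol configuration in 24–31 (S) is a free choice because C3 ends as the ketone. Compounds 1, 5 and 9 are commercial.

**Route**

Step 1
Reactants: 1 (E)-3-methylpent-2-en-4-yn-1-ol
Product: 2 [(2S,3S)-3-ethynyl-3-methyloxiran-2-yl]methanol
Conditions: t-BuOOH, Ti(OiPr)4 (cat.), L-(+)-diisopropyl tartrate (cat.), 4 Å MS, CH2Cl2, −20 °C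
Reagents that add atoms: tert-butyl hydroperoxide, CC(C)(C)OO
Why: Sharpless asymmetric epoxidation, in which the L-(+)-tartrate catalyst epoxidises the allylic alcohol on the face that gives the (2S,3S)-epoxide (same sense as for other 3,3-disubstituted allylic alcohols) and so fixes the future C10 centre, the conjugated alkyne being inert.

Step 2
Reactants: 2 [(2S,3S)-3-ethynyl-3-methyloxiran-2-yl]methanol
Product: 3 (R)-3-methylpent-4-yne-1,3-diol
Conditions: Red-Al (1.2 equiv), THF, −20 → 0 °C; Rochelle salt work-up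
Reagents that add atoms: none
Why: Regioselective Red-Al opening of a 2,3-epoxy alcohol, in which the alkoxyaluminium hydride at the primary oxygen delivers hydride intramolecularly to C2 while the quaternary propargylic carbon cannot be attacked, so the C–O bond of the tertiary centre is retained (R) and limiting the hydride at low temperature should spare the alkyne.

Step 3
Reactants: 3 (R)-3-methylpent-4-yne-1,3-diol
Product: 4 (R)-3-methyl-3,5-bis(triethylsilyloxy)pent-1-yne
Conditions: TESOTf (2.5 equiv), 2,6-lutidine, CH2Cl2, −78 → 0 °C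
Reagents that add atoms: triethylsilyl triflate, CC[Si](CC)(CC)OS(=O)(=O)C(F)(F)F
Why: Exhaustive silylation protects the tertiary C10 hydroxyl and masks C8 as a primary TES ether that can later be removed selectively.

Step 4
Reactants: 5 prop-2-yn-1-ol (propargyl alcohol)
Product: 7 (Z)-3-iodo-2-methylprop-2-en-1-ol, via cyclic vinylmagnesium alkoxide 6 (not isolated)
Conditions: MeMgBr (3 equiv), CuI (10 mol %), THF, −10 °C → rt; then I2, −78 → 0 °C
Reagents that add atoms: methylmagnesium bromide, C[Mg]Br; iodine, II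
Why: Copper-catalysed anti-carbomagnesiation of propargyl alcohol (Duboudin reaction) puts methyl on the internal carbon and magnesium cis to the alkoxide in a five-membered chelate, so iodinolysis with retention gives the Z-iodide that encodes the Z-C4=C5 geometry.

Step 5
Reactants: 7 (Z)-3-iodo-2-methylprop-2-en-1-ol
Product: 8 tert-butyl{[(Z)-3-iodo-2-methylprop-2-en-1-yl]oxy}dimethylsilane
Conditions: TBSCl, imidazole, CH2Cl2, 0 °C → rt
Reagents that add atoms: tert-butyldimethylsilyl chloride, CC(C)(C)[Si](C)(C)Cl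
Why: Standard silylation masks the C3 hydroxyl before halogen–lithium exchange and prevents cyclisation of the later Z-γ-oxygenated ketone.

Step 6
Reactants: 9 tert-butyldimethyl(prop-2-yn-1-yloxy)silane
Product: 11 4-[(tert-butyldimethylsilyl)oxy]-N-methoxy-N-methylbut-2-ynamide, via lithium acetylide 10 (not isolated)
Conditions: n-BuLi, THF, −78 °C; then ClC(O)N(OMe)Me, −78 → 0 °C
Reagents that add atoms: N-methoxy-N-methylcarbamoyl chloride, CON(C)C(=O)Cl
Why: Acylation of the lithium acetylide with the carbamoyl chloride gives the Weinreb ynamide that carries C6, C7, C11 and C13.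

Step 7
Reactants: 8 tert-butyl{[(Z)-3-iodo-2-methylprop-2-en-1-yl]oxy}dimethylsilane; 11 4-[(tert-butyldimethylsilyl)oxy]-N-methoxy-N-methylbut-2-ynamide
Product: 14 (Z)-1,7-bis[(tert-butyldimethylsilyl)oxy]-6-methylhept-5-en-2-yn-4-one, via Z-vinyllithium 12 (not isolated), via tetrahedral lithium chelate 13 (not isolated)
Conditions: t-BuLi (2.1 equiv), Et2O, −78 °C; then 11, −78 °C; AcOH/aq. NH4Cl quench at −78 °C
Reagents that add atoms: none
Why: Iodine–lithium exchange with retention of the Z geometry followed by Weinreb ketone synthesis, where the stable N-methoxy chelate prevents over-addition and −78 °C in ether suppresses 1,4-O→C silyl migration.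

Step 8
Reactants: 14 (Z)-1,7-bis[(tert-butyldimethylsilyl)oxy]-6-methylhept-5-en-2-yn-4-one
Product: 15 (4R,5Z)-1,7-bis[(tert-butyldimethylsilyl)oxy]-6-methylhept-5-en-2-yn-4-ol
Conditions: Ru[(R,R)-TsDPEN](p-cymene) (3 mol %), i-PrOH, rt
Reagents that add atoms: none
Why: Noyori asymmetric transfer hydrogenation of an ynone, in which the alkynyl group takes the place normally held by an aryl group in the CH/π-controlled transition state, so the (R,R)-catalyst should give the (R)-propargylic alcohol (C6) without touching C=C or C≡C.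

Step 9
Reactants: 15 (4R,5Z)-1,7-bis[(tert-butyldimethylsilyl)oxy]-6-methylhept-5-en-2-yn-4-ol
Product: 17 (2Z,4R,5Z)-1,7-bis[(tert-butyldimethylsilyl)oxy]-2-iodo-6-methylhepta-2,5-dien-4-ol, via cyclic vinylalanate 16 (not isolated)
Conditions: Red-Al (1.5 equiv), THF, 0 °C; then I2, THF, −78 → 0 °C
Reagents that add atoms: iodine, II
Why: Hydroxyl-directed trans-hydroalumination of the propargylic alcohol adds hydride to C7 and aluminium to C11 within a five-membered alkoxyaluminate, and iodinolysis with retention places iodine on C11 cis to the C6 carbinol.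

Step 10
Reactants: 17 (2Z,4R,5Z)-1,7-bis[(tert-butyldimethylsilyl)oxy]-2-iodo-6-methylhepta-2,5-dien-4-ol
Product: 18 (5R)-3-{[(tert-butyldimethylsilyl)oxy]methyl}-5-{(1Z)-3-[(tert-butyldimethylsilyl)oxy]-2-methylprop-1-en-1-yl}furan-2(5H)-one
Conditions: PdCl2(PPh3)2 (5 mol %), CO (1 atm), i-Pr2NEt, THF, 40 °C
Reagents that add atoms: carbon monoxide, [C-]#[O+]
Why: Palladium-catalysed carbonylative lactonisation of a (Z)-γ-hydroxy vinyl iodide (oxidative addition, CO insertion, capture of the acylpalladium by the cis hydroxyl) closes the butenolide and brings in C12 without touching C6, the hindered weak base limiting γ-epimerisation.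

Step 11
Reactants: 18 (5R)-3-{[(tert-butyldimethylsilyl)oxy]methyl}-5-{(1Z)-3-[(tert-butyldimethylsilyl)oxy]-2-methylprop-1-en-1-yl}furan-2(5H)-one
Product: 19 (5R)-3-(hydroxymethyl)-5-[(1Z)-3-hydroxy-2-methylprop-1-en-1-yl]furan-2(5H)-one
Conditions: HF·pyridine, pyridine, THF, 0 °C → rt
Reagents that add atoms: none
Why: Fluoride cleavage of both primary TBS ethers under buffered, non-basic conditions that should not epimerise the acidic γ-position of the butenolide.

Step 12
Reactants: 19 (5R)-3-(hydroxymethyl)-5-[(1Z)-3-hydroxy-2-methylprop-1-en-1-yl]furan-2(5H)-one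
Product: 20 (2Z)-3-[(2R)-4-(hydroxymethyl)-5-oxo-2,5-dihydrofuran-2-yl]-2-methylprop-2-enal
Conditions: activated MnO2 (excess), CH2Cl2, rt
Reagents that add atoms: none
Why: Chemoselective allylic oxidation with MnO2, which should oxidise the alcohol on the electron-rich trisubstituted alkene much faster than the hydroxymethyl group on the electron-poor butenolide, the neutral heterogeneous conditions preserving the Z-enal.

Step 13
Reactants: 20 (2Z)-3-[(2R)-4-(hydroxymethyl)-5-oxo-2,5-dihydrofuran-2-yl]-2-methylprop-2-enal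
Product: 21 {(5R)-5-[(1Z)-2-methyl-3-oxoprop-1-en-1-yl]-2-oxo-2,5-dihydrofuran-3-yl}methyl acetate
Conditions: Ac2O, pyridine, CH2Cl2, 0 °C
Reagents that add atoms: acetic anhydride, CC(=O)OC(C)=O
Why: Acetylation turns the C13 hydroxyl into the leaving group needed later for π-allylpalladium formation and removes the acidic proton before the organozinc addition.

Step 14
Reactants: 4 (R)-3-methyl-3,5-bis(triethylsilyloxy)pent-1-yne; 21 {(5R)-5-[(1Z)-2-methyl-3-oxoprop-1-en-1-yl]-2-oxo-2,5-dihydrofuran-3-yl}methyl acetate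
Product: 24 {(5R)-5-[(1Z,3S,4E,6R)-3-hydroxy-2,6-dimethyl-6,8-bis(triethylsilyloxy)octa-1,4-dien-1-yl]-2-oxo-2,5-dihydrofuran-3-yl}methyl acetate, via E-alkenyl dicyclohexylborane 22 (not isolated), via E-alkenyl methyl zinc 23 (not isolated)
Conditions: 4 (1.5 equiv), Cy2BH, toluene, 0 °C → rt; Me2Zn, −78 °C; (−)-MIB (10 mol %), then 21, −20 → 0 °C; aq. NH4Cl
Reagents that add atoms: none
Why: Hydroboration, boron-to-zinc transmetalation and amino-alcohol-catalysed alkenylzinc addition (Oppolzer-type), where syn-hydroboration fixes the E-C1=C2 alkene and the (−)-MIB–zinc catalyst, which delivers alkenyl groups to the Si face of aldehydes, should set C3 as S, the lactone and allylic acetate being inert to the alkenylzinc.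

Step 15
Reactants: 24 {(5R)-5-[(1Z,3S,4E,6R)-3-hydroxy-2,6-dimethyl-6,8-bis(triethylsilyloxy)octa-1,4-dien-1-yl]-2-oxo-2,5-dihydrofuran-3-yl}methyl acetate
Product: 25 {(5R)-5-[(1Z,3S,4E,6R)-3-[(tert-butyldimethylsilyl)oxy]-2,6-dimethyl-6,8-bis(triethylsilyloxy)octa-1,4-dien-1-yl]-2-oxo-2,5-dihydrofuran-3-yl}methyl acetate
Conditions: TBSOTf, 2,6-lutidine, CH2Cl2, −78 °C
Reagents that add atoms: tert-butyldimethylsilyl triflate, CC(C)(C)[Si](C)(C)OS(=O)(=O)C(F)(F)F
Why: Silylation of the hindered bis-allylic C3 alcohol with a silyl triflate and a non-nucleophilic base at low temperature, conditions that leave the allylic acetate untouched.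

Step 16
Reactants: 25 {(5R)-5-[(1Z,3S,4E,6R)-3-[(tert-butyldimethylsilyl)oxy]-2,6-dimethyl-6,8-bis(triethylsilyloxy)octa-1,4-dien-1-yl]-2-oxo-2,5-dihydrofuran-3-yl}methyl acetate
Product: 26 (5R)-5-{(1Z,3S,4E,6R)-3-[(tert-butyldimethylsilyl)oxy]-2,6-dimethyl-6,8-bis(triethylsilyloxy)octa-1,4-dien-1-yl}-3-[(tributylstannyl)methyl]furan-2(5H)-one
Conditions: Bu3SnAlEt2 (stock solution), Pd(PPh3)4 (5 mol %), THF, 0 °C → rt
Reagents that add atoms: (tributylstannyl)diethylaluminium, CCCC[Sn](CCCC)(CCCC)[Al](CC)CC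
Why: Palladium-catalysed stannylation of an allylic acetate (Tsuji–Trost ionisation, then stannyl transfer from aluminium), in which tin is delivered to the less hindered terminus C13 of the 2-acyl π-allyl complex to give the conjugated 3-(stannylmethyl)butenolide.

Step 17
Reactants: 26 (5R)-5-{(1Z,3S,4E,6R)-3-[(tert-butyldimethylsilyl)oxy]-2,6-dimethyl-6,8-bis(triethylsilyloxy)octa-1,4-dien-1-yl}-3-[(tributylstannyl)methyl]furan-2(5H)-one
Product: 27 (5R)-5-{(1Z,3S,4E,6R)-3-[(tert-butyldimethylsilyl)oxy]-8-hydroxy-2,6-dimethyl-6-(triethylsilyloxy)octa-1,4-dien-1-yl}-3-[(tributylstannyl)methyl]furan-2(5H)-one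
Conditions: PPTS (cat.), MeOH/CH2Cl2, 0 °C
Reagents that add atoms: none
Why: Acid-catalysed methanolysis removes the primary TES ether far faster than the tertiary TES or secondary TBS ether, and the weak acid should not protodestannylate the electron-poor allylstannane.

Step 18
Reactants: 27 (5R)-5-{(1Z,3S,4E,6R)-3-[(tert-butyldimethylsilyl)oxy]-8-hydroxy-2,6-dimethyl-6-(triethylsilyloxy)octa-1,4-dien-1-yl}-3-[(tributylstannyl)methyl]furan-2(5H)-one
Product: 28 (3R,4E,6S,7Z)-6-[(tert-butyldimethylsilyl)oxy]-3,7-dimethyl-8-{(2R)-5-oxo-4-[(tributylstannyl)methyl]-2,5-dihydrofuran-2-yl}-3-(triethylsilyloxy)octa-4,7-dienal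
Conditions: Dess–Martin periodinane, NaHCO3, CH2Cl2, 0 °C
Reagents that add atoms: none
Why: Buffered Dess–Martin oxidation converts the primary alcohol into the C8 aldehyde under neutral conditions that tolerate the allylstannane and the silyl ethers.

Step 19
Reactants: 28 (3R,4E,6S,7Z)-6-[(tert-butyldimethylsilyl)oxy]-3,7-dimethyl-8-{(2R)-5-oxo-4-[(tributylstannyl)methyl]-2,5-dihydrofuran-2-yl}-3-(triethylsilyloxy)octa-4,7-dienal
Product: 29 (3aR,4R,6R,7E,9S,10Z,11aR)-9-[(tert-butyldimethylsilyl)oxy]-4-hydroxy-6,10-dimethyl-3-methylidene-6-(triethylsilyloxy)-3a,4,5,6,9,11a-hexahydrocyclodeca[b]furan-2(3H)-one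
Conditions: BF3·OEt2 (2 equiv), 2,6-di-tert-butyl-4-methylpyridine, CH2Cl2, −78 °C, slow addition of 28 to 1 mM; aq. NaHCO3 at −78 °C
Reagents that add atoms: none
Why: BF3 binds the C8 aldehyde and the allylstannane attacks through its γ-carbon C7 (SE2′), the C13–Sn bond feeding electrons through C11=C7 so that loss of tin moves the double bond to C11=C13 and the α-methylene lactone appears. The closest known reactions are Lewis-acid-promoted macrocyclisations of allylstannane aldehydes and γ-selective additions of 2-(alkoxycarbonyl)allyl metals to aldehydes. The ten-membered carbocycle closes by carbonyl addition in a 10-exo-trig mode (C=O exocyclic to the new ring), helped by the turn imposed by the Z-C4=C5 alkene and the butenolide and by high dilution. C7 is set by C6, because the new bond forms on the butenolide face opposite the C5 branch and gives the trans-fused lactone, the only arrangement in which the chain spans C6 and C7 without eclipsing. C8 is set by the open antiperiplanar transition state (C8=O anti to C11=C7, C9 anti to C6), which should give the 7R,8R relationship with the C8 oxygen syn to C6. The step needs γ- over α-attack (inherent to SE2′; α-attack would require a twelve-membered ring) and no competing electrophile, which the C3 silyl ether secures, while the hindered pyridine scavenges acid that could cleave the stannane or the allylic silyl ethers.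

Step 20
Reactants: 29 (3aR,4R,6R,7E,9S,10Z,11aR)-9-[(tert-butyldimethylsilyl)oxy]-4-hydroxy-6,10-dimethyl-3-methylidene-6-(triethylsilyloxy)-3a,4,5,6,9,11a-hexahydrocyclodeca[b]furan-2(3H)-one
Product: 30 (3aR,4R,6R,7E,9S,10Z,11aR)-9-[(tert-butyldimethylsilyl)oxy]-6,10-dimethyl-3-methylidene-2-oxo-6-(triethylsilyloxy)-2,3,3a,4,5,6,9,11a-octahydrocyclodeca[b]furan-4-yl 2-methylpropanoate
Conditions: (i-PrCO)2O, Et3N, DMAP (cat.), CH2Cl2, 0 °C
Reagents that add atoms: isobutyric anhydride, CC(C)C(=O)OC(=O)C(C)C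
Why: DMAP-catalysed acylation of the C8 secondary alcohol with retention, done promptly so that the free 8-hydroxyl cannot translactonise onto C12.

Step 21
Reactants: 30 (3aR,4R,6R,7E,9S,10Z,11aR)-9-[(tert-butyldimethylsilyl)oxy]-6,10-dimethyl-3-methylidene-2-oxo-6-(triethylsilyloxy)-2,3,3a,4,5,6,9,11a-octahydrocyclodeca[b]furan-4-yl 2-methylpropanoate
Product: 31 (3aR,4R,6R,7E,9S,10Z,11aR)-6,9-dihydroxy-6,10-dimethyl-3-methylidene-2-oxo-2,3,3a,4,5,6,9,11a-octahydrocyclodeca[b]furan-4-yl 2-methylpropanoate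
Conditions: HF·pyridine, pyridine, THF, 0 °C → rt
Reagents that add atoms: none
Why: Buffered HF·pyridine cleaves the secondary TBS and the tertiary TES ether while tolerating the α-methylene lactone and the ester, which basic fluoride sources would endanger.

Step 22
Reactants: 31 (3aR,4R,6R,7E,9S,10Z,11aR)-6,9-dihydroxy-6,10-dimethyl-3-methylidene-2-oxo-2,3,3a,4,5,6,9,11a-octahydrocyclodeca[b]furan-4-yl 2-methylpropanoate
Product: 32 (3aR,4R,6R,7E,10Z,11aR)-6-hydroxy-6,10-dimethyl-3-methylidene-2,9-dioxo-2,3,3a,4,5,6,9,11a-octahydrocyclodeca[b]furan-4-yl 2-methylpropanoate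
Conditions: activated MnO2, CH2Cl2, rt
Reagents that add atoms: none
Why: Allylic oxidation with MnO2 affects only the bis-allylic secondary C3 alcohol (the C10 alcohol is tertiary) and gives the cross-conjugated dienone.

Step 23
Reactants: 32 (3aR,4R,6R,7E,10Z,11aR)-6-hydroxy-6,10-dimethyl-3-methylidene-2,9-dioxo-2,3,3a,4,5,6,9,11a-octahydrocyclodeca[b]furan-4-yl 2-methylpropanoate
Product: 33 CNP0273626.1, the (1R,2R)-1,2-epoxide of 32
Conditions: t-BuOOH (anhydrous, in decane), DBU, CH2Cl2, 0 °C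
Reagents that add atoms: tert-butyl hydroperoxide, CC(C)(C)OO
Why: Weitz–Scheffer nucleophilic epoxidation assisted by the C10 hydroxyl, which hydrogen-bonds the peroxide anion and guides it to C1 on the open outer face of the E-enone (C10 methyl in the alkene plane, hydroxyl on the attacked face) so that the trans (1R,2R)-epoxide should form, while C4=C5 (α-methylated, no directing hydroxyl) and the less electrophilic acrylate C11=C13 should stay intact.

**Compound list**

1 | (E)-3-methylpent-2-en-4-yn-1-ol | C#C/C(C)=C/CO | starting material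
2 | [(2S,3S)-3-ethynyl-3-methyloxiran-2-yl]methanol | OC[C@@H]1O[C@@]1(C)C#C | intermediate
3 | (R)-3-methylpent-4-yne-1,3-diol | C#C[C@](C)(O)CCO | intermediate
4 | (R)-3-methyl-3,5-bis(triethylsilyloxy)pent-1-yne | C#C[C@](C)(O[Si](CC)(CC)CC)CCO[Si](CC)(CC)CC | intermediate
5 | prop-2-yn-1-ol (propargyl alcohol) | C#CCO | starting material
6 | 4-methyl-2,5-dihydro-1,2-oxamagnesole (cyclic vinylmagnesium alkoxide) | CC1=C[Mg]OC1 | intermediate (not isolated)
7 | (Z)-3-iodo-2-methylprop-2-en-1-ol | OC/C(C)=C\I | intermediate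
8 | tert-butyl{[(Z)-3-iodo-2-methylprop-2-en-1-yl]oxy}dimethylsilane | CC(C)(C)[Si](C)(C)OC/C(C)=C\I | intermediate
9 | tert-butyldimethyl(prop-2-yn-1-yloxy)silane | C#CCO[Si](C)(C)C(C)(C)C | starting material
10 | lithium acetylide of 9 | [Li]C#CCO[Si](C)(C)C(C)(C)C | intermediate (not isolated)
11 | 4-[(tert-butyldimethylsilyl)oxy]-N-methoxy-N-methylbut-2-ynamide | CON(C)C(=O)C#CCO[Si](C)(C)C(C)(C)C | intermediate
12 | (Z)-vinyllithium from 8 | CC(C)(C)[Si](C)(C)OC/C(C)=C\[Li] | intermediate (not isolated)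
13 | tetrahedral lithium N-methoxy-N-methylaminal alkoxide from 12 and 11 | CC(C)(C)[Si](C)(C)OC/C(C)=C\C(O[Li])(N(C)OC)C#CCO[Si](C)(C)C(C)(C)C | intermediate (not isolated)
14 | (Z)-1,7-bis[(tert-butyldimethylsilyl)oxy]-6-methylhept-5-en-2-yn-4-one | CC(C)(C)[Si](C)(C)OC/C(C)=C\C(=O)C#CCO[Si](C)(C)C(C)(C)C | intermediate
15 | (4R,5Z)-1,7-bis[(tert-butyldimethylsilyl)oxy]-6-methylhept-5-en-2-yn-4-ol | CC(C)(C)[Si](C)(C)OC/C(C)=C\[C@@H](O)C#CCO[Si](C)(C)C(C)(C)C | intermediate
16 | cyclic sodium alkoxy(vinyl)aluminate from 15 (Al on C11, O on C6) | [Na+].COCCO[Al-]1(OCCOC)O[C@H](/C=C(/C)CO[Si](C)(C)C(C)(C)C)C=C1CO[Si](C)(C)C(C)(C)C | intermediate (not isolated)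
17 | (2Z,4R,5Z)-1,7-bis[(tert-butyldimethylsilyl)oxy]-2-iodo-6-methylhepta-2,5-dien-4-ol | CC(C)(C)[Si](C)(C)OC/C(C)=C\[C@@H](O)/C=C(\I)CO[Si](C)(C)C(C)(C)C | intermediate
18 | (5R)-3-{[(tert-butyldimethylsilyl)oxy]methyl}-5-{(1Z)-3-[(tert-butyldimethylsilyl)oxy]-2-methylprop-1-en-1-yl}furan-2(5H)-one | CC(C)(C)[Si](C)(C)OC/C(C)=C\[C@H]1OC(=O)C(CO[Si](C)(C)C(C)(C)C)=C1 | intermediate
19 | (5R)-3-(hydroxymethyl)-5-[(1Z)-3-hydroxy-2-methylprop-1-en-1-yl]furan-2(5H)-one | OC/C(C)=C\[C@H]1OC(=O)C(CO)=C1 | intermediate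
20 | (2Z)-3-[(2R)-4-(hydroxymethyl)-5-oxo-2,5-dihydrofuran-2-yl]-2-methylprop-2-enal | O=C/C(C)=C\[C@H]1OC(=O)C(CO)=C1 | intermediate
21 | {(5R)-5-[(1Z)-2-methyl-3-oxoprop-1-en-1-yl]-2-oxo-2,5-dihydrofuran-3-yl}methyl acetate | O=C/C(C)=C\[C@H]1OC(=O)C(COC(C)=O)=C1 | intermediate
22 | (E)-alkenyl(dicyclohexyl)borane from 4 | CC[Si](CC)(CC)OCC[C@@](C)(O[Si](CC)(CC)CC)/C=C/B(C1CCCCC1)C1CCCCC1 | intermediate (not isolated)
23 | (E)-alkenyl(methyl)zinc from 22 | CC[Si](CC)(CC)OCC[C@@](C)(O[Si](CC)(CC)CC)/C=C/[Zn]C | intermediate (not isolated)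
24 | {(5R)-5-[(1Z,3S,4E,6R)-3-hydroxy-2,6-dimethyl-6,8-bis(triethylsilyloxy)octa-1,4-dien-1-yl]-2-oxo-2,5-dihydrofuran-3-yl}methyl acetate | CC[Si](CC)(CC)OCC[C@@](C)(O[Si](CC)(CC)CC)/C=C/[C@H](O)/C(C)=C\[C@H]1OC(=O)C(COC(C)=O)=C1 | intermediate
25 | {(5R)-5-[(1Z,3S,4E,6R)-3-[(tert-butyldimethylsilyl)oxy]-2,6-dimethyl-6,8-bis(triethylsilyloxy)octa-1,4-dien-1-yl]-2-oxo-2,5-dihydrofuran-3-yl}methyl acetate | CC[Si](CC)(CC)OCC[C@@](C)(O[Si](CC)(CC)CC)/C=C/[C@H](O[Si](C)(C)C(C)(C)C)/C(C)=C\[C@H]1OC(=O)C(COC(C)=O)=C1 | intermediate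
26 | (5R)-5-{(1Z,3S,4E,6R)-3-[(tert-butyldimethylsilyl)oxy]-2,6-dimethyl-6,8-bis(triethylsilyloxy)octa-1,4-dien-1-yl}-3-[(tributylstannyl)methyl]furan-2(5H)-one | CC[Si](CC)(CC)OCC[C@@](C)(O[Si](CC)(CC)CC)/C=C/[C@H](O[Si](C)(C)C(C)(C)C)/C(C)=C\[C@H]1OC(=O)C(C[Sn](CCCC)(CCCC)CCCC)=C1 | intermediate
27 | (5R)-5-{(1Z,3S,4E,6R)-3-[(tert-butyldimethylsilyl)oxy]-8-hydroxy-2,6-dimethyl-6-(triethylsilyloxy)octa-1,4-dien-1-yl}-3-[(tributylstannyl)methyl]furan-2(5H)-one | OCC[C@@](C)(O[Si](CC)(CC)CC)/C=C/[C@H](O[Si](C)(C)C(C)(C)C)/C(C)=C\[C@H]1OC(=O)C(C[Sn](CCCC)(CCCC)CCCC)=C1 | intermediate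
28 | (3R,4E,6S,7Z)-6-[(tert-butyldimethylsilyl)oxy]-3,7-dimethyl-8-{(2R)-5-oxo-4-[(tributylstannyl)methyl]-2,5-dihydrofuran-2-yl}-3-(triethylsilyloxy)octa-4,7-dienal (cyclisation precursor) | O=CC[C@@](C)(O[Si](CC)(CC)CC)/C=C/[C@H](O[Si](C)(C)C(C)(C)C)/C(C)=C\[C@H]1OC(=O)C(C[Sn](CCCC)(CCCC)CCCC)=C1 | intermediate
29 | (3aR,4R,6R,7E,9S,10Z,11aR)-9-[(tert-butyldimethylsilyl)oxy]-4-hydroxy-6,10-dimethyl-3-methylidene-6-(triethylsilyloxy)-3a,4,5,6,9,11a-hexahydrocyclodeca[b]furan-2(3H)-one (cyclisation product) | C=C1C(=O)O[C@@H]2/C=C(/C)[C@@H](O[Si](C)(C)C(C)(C)C)/C=C/[C@](C)(O[Si](CC)(CC)CC)C[C@@H](O)[C@@H]12 | intermediate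
30 | 8-O-isobutyrate of 29 | C=C1C(=O)O[C@@H]2/C=C(/C)[C@@H](O[Si](C)(C)C(C)(C)C)/C=C/[C@](C)(O[Si](CC)(CC)CC)C[C@@H](OC(=O)C(C)C)[C@@H]12 | intermediate
31 | (3aR,4R,6R,7E,9S,10Z,11aR)-6,9-dihydroxy-6,10-dimethyl-3-methylidene-2-oxo-2,3,3a,4,5,6,9,11a-octahydrocyclodeca[b]furan-4-yl 2-methylpropanoate | C=C1C(=O)O[C@@H]2/C=C(/C)[C@@H](O)/C=C/[C@](C)(O)C[C@@H](OC(=O)C(C)C)[C@@H]12 | intermediate
32 | (3aR,4R,6R,7E,10Z,11aR)-6-hydroxy-6,10-dimethyl-3-methylidene-2,9-dioxo-2,3,3a,4,5,6,9,11a-octahydrocyclodeca[b]furan-4-yl 2-methylpropanoate | C=C1C(=O)O[C@@H]2/C=C(/C)C(=O)/C=C/[C@](C)(O)C[C@@H](OC(=O)C(C)C)[C@@H]12 | intermediate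
33 | CNP0273626.1, (1R,2R)-1,2-epoxide of 32 (1R,2R,6R,7R,8R,10R; 4Z) | C=C1C(=O)O[C@@H]2/C=C(/C)C(=O)[C@@H]3O[C@H]3[C@](C)(O)C[C@@H](OC(=O)C(C)C)[C@@H]12 | target

**Step count and risks**

Total: 23 steps. Longest linear sequence: 19 steps (5 → 33 through steps 4, 5 and 7–23).

Steps most likely to fail:

1. Step 19 (macrocyclisation). The ester-deactivated allylstannane may add too slowly, so that oligomerisation or protodestannylation takes over. The Lewis acid may ionise the bis-allylic C3 or the tertiary allylic C10 silyl ether. The aldehyde may be attacked on the wrong face. Fallback (Barbier-type closure of the same bond under neutral conditions): setting out from acetate 25, selective methanolysis of the primary TES ether (PPTS, MeOH) gives the 8-hydroxy acetate F1, and Dess–Martin oxidation gives the acetoxy aldehyde F2. Pd(PPh3)4 (cat.) with InI in THF then converts the allylic acetate through its π-allylpalladium complex into an allylindium species that adds through C7 to the C8 aldehyde in a cyclic six-membered transition state. This closed transition state is expected to favour the C8 epimer of 29, the 8-epi alcohol F3, which is esterified with inversion (Mitsunobu reaction: isobutyric acid, PPh3, DIAD) and so returns to the route at 30. Any 29 formed directly continues with step 20.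

2. Step 23 (epoxidation). Peroxide may add at C5 or C13 instead of C1, facial selectivity on C1=C2 may be poor, or the base may damage the lactone or ester. Fallback (directed electrophilic epoxidation before the ketone is made): setting out from diol 31, selective silylation of the secondary C3 hydroxyl (TESCl, imidazole) gives the mono-TES ether F4, whose only free allylic hydroxyl is at C10. VO(acac)2/t-BuOOH then epoxidises only C1=C2, from the face of the C10 hydroxyl, to give the epoxy alcohol F5. HF·pyridine releases the epoxy diol F6, and Dess–Martin oxidation of the C3 alcohol returns to the route at 33.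

3. Step 14 (fragment union). The Z-enal may isomerise under the Lewis-acidic zinc species, hydroboration of the hindered alkyne may be incomplete, or facial selectivity at C3 may be low. Fallback (halide-based coupling): setting out from alkyne 4, hydrozirconation and iodinolysis (Cp2Zr(H)Cl; I2) give the (E)-vinyl iodide F7. An asymmetric Nozaki–Hiyama–Kishi coupling of F7 with aldehyde 21 (CrCl2, NiCl2 cat., chiral sulfonamide ligand) forms the same C2–C3 bond and returns to the route at 24.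

**Further compounds**

F1 | step 19 | {(5R)-5-[(1Z,3S,4E,6R)-3-[(tert-butyldimethylsilyl)oxy]-8-hydroxy-2,6-dimethyl-6-(triethylsilyloxy)octa-1,4-dien-1-yl]-2-oxo-2,5-dihydrofuran-3-yl}methyl acetate | OCC[C@@](C)(O[Si](CC)(CC)CC)/C=C/[C@H](O[Si](C)(C)C(C)(C)C)/C(C)=C\[C@H]1OC(=O)C(COC(C)=O)=C1
F2 | step 19 | {(5R)-5-[(1Z,3S,4E,6R)-3-[(tert-butyldimethylsilyl)oxy]-2,6-dimethyl-8-oxo-6-(triethylsilyloxy)octa-1,4-dien-1-yl]-2-oxo-2,5-dihydrofuran-3-yl}methyl acetate | O=CC[C@@](C)(O[Si](CC)(CC)CC)/C=C/[C@H](O[Si](C)(C)C(C)(C)C)/C(C)=C\[C@H]1OC(=O)C(COC(C)=O)=C1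
F3 | step 19 | C8 epimer of 29 (4S alcohol) | C=C1C(=O)O[C@@H]2/C=C(/C)[C@@H](O[Si](C)(C)C(C)(C)C)/C=C/[C@](C)(O[Si](CC)(CC)CC)C[C@H](O)[C@@H]12
F4 | step 23 | C3 triethylsilyl ether of 31 (C10 hydroxyl free) | C=C1C(=O)O[C@@H]2/C=C(/C)[C@@H](O[Si](CC)(CC)CC)/C=C/[C@](C)(O)C[C@@H](OC(=O)C(C)C)[C@@H]12
F5 | step 23 | 1,2-epoxide of F4 (epoxide configured as in 33) | C=C1C(=O)O[C@@H]2/C=C(/C)[C@@H](O[Si](CC)(CC)CC)[C@@H]3O[C@H]3[C@](C)(O)C[C@@H](OC(=O)C(C)C)[C@@H]12
F6 | step 23 | 1,2-epoxide of 31 (C3 alcohol, epoxide configured as in 33) | C=C1C(=O)O[C@@H]2/C=C(/C)[C@@H](O)[C@@H]3O[C@H]3[C@](C)(O)C[C@@H](OC(=O)C(C)C)[C@@H]12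
F7 | step 14 | (R,E)-1-iodo-3-methyl-3,5-bis(triethylsilyloxy)pent-1-ene | CC[Si](CC)(CC)OCC[C@@](C)(O[Si](CC)(CC)CC)/C=C/I
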